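Everything rests on cutting the C2''–C3'' bond in ring C of the 2,3-cis flavanone (unit 2). C2'' is a benzylic carbon bound to the ring A oxygen O1''; with ring C open it is the CH2 of a 4-benzyloxybenzyl aryl ether standing 1,6 to C3'', and because O1'' and the C5'' oxygen are equivalent ortho oxygens, both can carry that group. A chiral dirhodium carboxylate turns a C3'' diazo ketone into a carbenoid that inserts into this benzylic C–H bond, closing ring C and setting C2'' and C3'' in one operation. The precursor is the 2,3-trans flavanone (unit 1) bearing at C3 the chain C(=N2)–C(=O)–aryl.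

Key step: step 9

**Remarks on the chemistry**

- Locants: unit 1 (unprimed, its aryl ring primed) is the 4-methoxyphenyl flavanone and unit 2 (double-primed) the 4-hydroxyphenyl flavanone. The target is (2S,3R,2''S,3''S), so unit 1 is trans and unit 2 is cis.
- Assumption: which antipode of the chiral diene (step 3) and of the dirhodium carboxylate (step 9) gives the stated sense is settled by a trial run; for the diene, the antipode named is the first choice.
- Ring A of unit 2 is dressed in two operations: the unchelated 4-hydroxyl (the later C7'' oxygen) takes a plain benzyl group first, then both equivalent ortho hydroxyls take the 4-benzyloxybenzyl group together.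
- The substrate of step 9 is already a single enantiomer, so the catalyst exerts diastereocontrol there.
- Intermediates made with stoichiometric reagents and used without isolation are numbered. Catalyst-bound species and the mixture of partly deprotected phenols in step 10 are not single compounds and carry no number.

**Route**

Step 1
Reactants: 1 2',4',6'-trihydroxyacetophenone
Product: 2 1-[2,4-bis(benzyloxy)-6-hydroxyphenyl]ethan-1-one
Conditions: BnBr (2.1 equiv), K2CO3 (2.2 equiv), DMF, 0 °C to rt
Reagents that add atoms: benzyl bromide, BrCc1ccccc1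
Why: Williamson ether synthesis: the 4-hydroxyl and one ortho hydroxyl are alkylated, while the second ortho hydroxyl, held in a hydrogen bond to the acetyl carbonyl, is left free for the later ring closure.

Step 2
Reactants: 2 1-[2,4-bis(benzyloxy)-6-hydroxyphenyl]ethan-1-one
Product: 4 5,7-bis(benzyloxy)-4H-chromen-4-one, via enaminone 3 (not isolated)
Conditions: Me2NCH(OMe)2 (3 equiv), toluene, 95 °C; concentrate; conc. HCl, CH2Cl2, 40 °C
Reagents that add atoms: N,N-dimethylformamide dimethyl acetal, COC(OC)N(C)C
Why: Condensation of the acetyl methyl group with the formamide acetal gives an enaminone, and acid then promotes conjugate addition of the free phenol with loss of dimethylamine, the standard enaminone route to 2,3-unsubstituted chromones.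

Step 3
Reactants: 4 5,7-bis(benzyloxy)-4H-chromen-4-one; 5 4-methoxyphenylboronic acid
Product: 6 (2S)-5,7-bis(benzyloxy)-2-(4-methoxyphenyl)chroman-4-one
Conditions: [RhCl(C2H4)2]2 (2.5 mol %), (1S,4S)-2,5-diphenylbicyclo[2.2.2]octa-2,5-diene (5.5 mol %), aq. KOH (20 mol %), toluene/H2O, 40 °C
Reagents that add atoms: none
Why: Rhodium-catalysed asymmetric conjugate addition of an arylboronic acid to a chromone (Hayashi–Miyaura reaction): the aryl–rhodium species carbometalates the C2=C3 bond from the face left open by the chiral diene, which sets C2 as S, and water protonates the rhodium enolate; little base and mild temperature keep the flavanone from opening.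

Step 4
Reactants: 1 2',4',6'-trihydroxyacetophenone
Product: 7 1-[4-(benzyloxy)-2,6-dihydroxyphenyl]ethan-1-one
Conditions: BnBr (0.95 equiv, slow addition), K2CO3 (1.0 equiv), DMF, 0 °C to rt
Reagents that add atoms: benzyl bromide, BrCc1ccccc1
Why: Williamson ether synthesis with the alkylating agent as the limiting reagent: the 4-hydroxyl, para to the acetyl group and not tied up in a hydrogen bond, is the most acidic and is alkylated first, while both ortho hydroxyls stay chelated to the carbonyl.

Step 5
Reactants: 7 1-[4-(benzyloxy)-2,6-dihydroxyphenyl]ethan-1-one; 8 4-benzyloxybenzyl chloride (two equivalents are incorporated)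
Product: 9 1-{4-(benzyloxy)-2,6-bis[(4-benzyloxybenzyl)oxy]phenyl}ethan-1-one
Conditions: 8 (2.5 equiv), K2CO3 (3.5 equiv), DMF, 70 °C
Reagents that add atoms: 4-benzyloxybenzyl chloride, ClCc1ccc(OCc2ccccc2)cc1 (compound 8; the second of the two equivalents that end up in 9)
Why: Exhaustive Williamson ether synthesis with a reactive benzylic chloride: excess reagent and heat alkylate both ortho hydroxyls, the second one despite its hydrogen bond to the carbonyl, and because the two positions are equivalent there is no selectivity to control.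

Step 6
Reactants: 9 1-{4-(benzyloxy)-2,6-bis[(4-benzyloxybenzyl)oxy]phenyl}ethan-1-one
Product: 12 1-{4-(benzyloxy)-2,6-bis[(4-benzyloxybenzyl)oxy]phenyl}-2-bromoethan-1-one, via lithium enolate 10 (not isolated), via trimethylsilyl enol ether 11 (not isolated)
Conditions: LiN(SiMe3)2, THF, −78 °C; Me3SiCl, −78 to 0 °C; concentrate; NBS, THF, −78 to 0 °C
Reagents that add atoms: N-bromosuccinimide, O=C1CCC(=O)N1Br (chlorotrimethylsilane, C[Si](C)(C)Cl, supplies the silyl group of intermediate 11 only)
Why: α-Bromination of a methyl ketone through its silyl enol ether: the enol ether reacts with N-bromosuccinimide far faster than the electron-rich ring A does, and no acid is released that could cleave the alkoxybenzyl ethers.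

Step 7
Reactants: 6 (2S)-5,7-bis(benzyloxy)-2-(4-methoxyphenyl)chroman-4-one; 12 1-{4-(benzyloxy)-2,6-bis[(4-benzyloxybenzyl)oxy]phenyl}-2-bromoethan-1-one
Product: 14 (2S,3R)-5,7-bis(benzyloxy)-3-(2-{4-(benzyloxy)-2,6-bis[(4-benzyloxybenzyl)oxy]phenyl}-2-oxoethyl)-2-(4-methoxyphenyl)chroman-4-one (2,3-trans), via lithium enolate 13 (not isolated)
Conditions: LiN(SiMe3)2 (1.05 equiv), THF, −78 °C; 12 (1.1 equiv), −78 to −40 °C; AcOH quench at −78 °C
Reagents that add atoms: none
Why: SN2 alkylation of a ketone lithium enolate with an α-bromo ketone to a 1,4-diketone: the enolate is formed and trapped at low temperature before it can open by loss of the ring A phenoxide, the doubly ortho-substituted aryl ketone of 12 is shielded against carbonyl attack, and the electrophile enters C3 opposite to the C2 aryl group, so that C3 is set as R (2,3-trans), which is also the more stable arrangement.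

Step 8
Reactants: 14 (2S,3R)-5,7-bis(benzyloxy)-3-(2-{4-(benzyloxy)-2,6-bis[(4-benzyloxybenzyl)oxy]phenyl}-2-oxoethyl)-2-(4-methoxyphenyl)chroman-4-one
Product: 17 (2S,3R)-5,7-bis(benzyloxy)-3-(2-{4-(benzyloxy)-2,6-bis[(4-benzyloxybenzyl)oxy]phenyl}-1-diazo-2-oxoethyl)-2-(4-methoxyphenyl)chroman-4-one, via lithium enolate 15 (not isolated), via trifluoroacetyl diketone 16 (not isolated)
Conditions: LiN(SiMe3)2 (1.1 equiv), THF, −78 °C; CF3CO2CH2CF3, −78 °C; aq. NH4Cl; then MsN3, Et3N, H2O (1 equiv), MeCN, rt
Reagents that add atoms: mesyl azide, CS(=O)(=O)N=[N+]=[N-] (2,2,2-trifluoroethyl trifluoroacetate, O=C(OCC(F)(F)F)C(F)(F)F, supplies the trifluoroacetyl group of intermediate 16 only)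
Why: Detrifluoroacetylative diazo transfer: the hindered amide base removes a proton from the less substituted side-chain CH2 in preference to the methine C3, Claisen-type trifluoroacetylation activates that carbon, and the sulfonyl azide then delivers N2 while the trifluoroacetyl group leaves as the N-sulfonyl amide; no new stereocentre is formed and C3 stays in its stable trans arrangement.

Step 9
Reactants: 17 (2S,3R)-5,7-bis(benzyloxy)-3-(2-{4-(benzyloxy)-2,6-bis[(4-benzyloxybenzyl)oxy]phenyl}-1-diazo-2-oxoethyl)-2-(4-methoxyphenyl)chroman-4-one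
Product: 18 (2S,3R)-5,7-bis(benzyloxy)-3-{(2S,3S)-7-(benzyloxy)-5-[(4-benzyloxybenzyl)oxy]-2-(4-benzyloxyphenyl)-4-oxochroman-3-yl}-2-(4-methoxyphenyl)chroman-4-one
Conditions: Rh2(PTTL)4, dirhodium tetrakis(N-phthaloyl-tert-leucinate) (2 mol %; catalyst enantiomer chosen for the (2''S,3''S) product), toluene, slow addition of 17, −60 to −20 °C
Reagents that add atoms: none
Why: Proposed new method: Rh2(PTTL)4 expels N2 from 17 to give an electrophilic carbenoid (divalent rhodium) at C3'' that inserts, through a concerted three-centre transition state with hydride-transfer character, into a benzylic C–H bond of one ortho 4-benzyloxybenzyl ether, forming C2''–C3'' and moving that hydrogen to C3''. The closest known reaction types are the closure of chroman-4-ones by carbenoid insertion of 2-alkoxyaryl α-diazo ketones into the O–CH bond and the cis-selective 1,5-insertion of aryldiazoacetates into benzylic ether C–H bonds with the same class of phthalimido carboxylate catalysts; what has not been shown is such an insertion at a carbenoid carbon that bears a branched, stereogenic alkyl group with a β-hydrogen, with the catalyst controlling both new centres. Ring C of unit 2 closes by 1,6-insertion to a six-membered ring, because the 1,5-position is the oxygen O1'', which has no C–H bond. C2'' and C3'' are set in the same transition state: the cis relation should follow from a chair-like arrangement with the C2'' aryl group pseudo-equatorial and hydrogen delivery to the carbenoid on the same side, and the absolute sense (2''S,3''S) is imposed by the chiral carboxylate pocket acting together with the resident C2 and C3 centres (matched antipode). The step needs insertion to outrun the 1,2-hydride shift from C3 and the attack of O1'' on the carbenoid (oxonium ylide, then [1,2]-benzyl shift); the substrate helps because the C4 carbonyl makes C3–H a poor hydride donor, C2''–H is activated both by oxygen and by the electron-rich aryl ring, and the aryl ether oxygen is a weak nucleophile, while bulky ligands and low temperature do the rest. No choice between the two ortho ethers arises because they are identical.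

Step 10
Reactants: 18 (2S,3R)-5,7-bis(benzyloxy)-3-{(2S,3S)-7-(benzyloxy)-5-[(4-benzyloxybenzyl)oxy]-2-(4-benzyloxyphenyl)-4-oxochroman-3-yl}-2-(4-methoxyphenyl)chroman-4-one
Product: 19 (2S,3R)-5,7-dihydroxy-3-[(2S,3S)-5,7-dihydroxy-2-(4-hydroxyphenyl)-4-oxochroman-3-yl]-2-(4-methoxyphenyl)chroman-4-one (target CNP0196568.6)
Conditions: H2 (1 atm), 10% Pd/C, THF/MeOH (1:1), rt
Reagents that add atoms: none
Why: Catalytic hydrogenolysis of benzylic C–O bonds: the five benzyl ethers give toluene and the 4-hydroxybenzyl aryl ether then left on the C5'' oxygen is cleaved as 4-methylphenol, whereas the methyl ether, both ketones and the cyclic C2–O1 and C2''–O1'' bonds should persist at 1 atm under neutral conditions, so that no stereocentre, the epimerisable C3'' included, is disturbed.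

**Compound list**

1 | 2',4',6'-trihydroxyacetophenone | CC(=O)c1c(O)cc(O)cc1O | starting material
2 | 1-[2,4-bis(benzyloxy)-6-hydroxyphenyl]ethan-1-one | CC(=O)c1c(O)cc(OCc2ccccc2)cc1OCc1ccccc1 | intermediate
3 | (E)-1-[2,4-bis(benzyloxy)-6-hydroxyphenyl]-3-(dimethylamino)prop-2-en-1-one | CN(C)/C=C/C(=O)c1c(O)cc(OCc2ccccc2)cc1OCc1ccccc1 | intermediate (not isolated)
4 | 5,7-bis(benzyloxy)-4H-chromen-4-one | O=c1ccoc2cc(OCc3ccccc3)cc(OCc3ccccc3)c12 | intermediate
5 | 4-methoxyphenylboronic acid | COc1ccc(B(O)O)cc1 | starting material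
6 | (2S)-5,7-bis(benzyloxy)-2-(4-methoxyphenyl)chroman-4-one | COc1ccc([C@H]2Oc3cc(OCc4ccccc4)cc(OCc4ccccc4)c3C(=O)C2)cc1 | intermediate
7 | 1-[4-(benzyloxy)-2,6-dihydroxyphenyl]ethan-1-one | CC(=O)c1c(O)cc(OCc2ccccc2)cc1O | intermediate
8 | 4-benzyloxybenzyl chloride | ClCc1ccc(OCc2ccccc2)cc1 | starting material
9 | 1-{4-(benzyloxy)-2,6-bis[(4-benzyloxybenzyl)oxy]phenyl}ethan-1-one | CC(=O)c1c(OCc2ccc(OCc3ccccc3)cc2)cc(OCc2ccccc2)cc1OCc1ccc(OCc2ccccc2)cc1 | intermediate
10 | lithium enolate of 9 (lithium 1-arylethen-1-olate) | C=C(O[Li])c1c(OCc2ccc(OCc3ccccc3)cc2)cc(OCc2ccccc2)cc1OCc1ccc(OCc2ccccc2)cc1 | intermediate (not isolated)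
11 | trimethylsilyl enol ether of 9 | C=C(O[Si](C)(C)C)c1c(OCc2ccc(OCc3ccccc3)cc2)cc(OCc2ccccc2)cc1OCc1ccc(OCc2ccccc2)cc1 | intermediate (not isolated)
12 | 1-{4-(benzyloxy)-2,6-bis[(4-benzyloxybenzyl)oxy]phenyl}-2-bromoethan-1-one | BrCC(=O)c1c(OCc2ccc(OCc3ccccc3)cc2)cc(OCc2ccccc2)cc1OCc1ccc(OCc2ccccc2)cc1 | intermediate
13 | lithium enolate of 6 (lithium (2S)-5,7-bis(benzyloxy)-2-(4-methoxyphenyl)-2H-chromen-4-olate) | COc1ccc([C@H]2Oc3cc(OCc4ccccc4)cc(OCc4ccccc4)c3C(O[Li])=C2)cc1 | intermediate (not isolated)
14 | (2S,3R)-5,7-bis(benzyloxy)-3-(2-{4-(benzyloxy)-2,6-bis[(4-benzyloxybenzyl)oxy]phenyl}-2-oxoethyl)-2-(4-methoxyphenyl)chroman-4-one | COc1ccc([C@H]2Oc3cc(OCc4ccccc4)cc(OCc4ccccc4)c3C(=O)[C@@H]2CC(=O)c2c(OCc3ccc(OCc4ccccc4)cc3)cc(OCc3ccccc3)cc2OCc2ccc(OCc3ccccc3)cc2)cc1 | intermediate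
15 | lithium (Z)-enolate of 14 at the side-chain CH2 | COc1ccc([C@H]2Oc3cc(OCc4ccccc4)cc(OCc4ccccc4)c3C(=O)[C@@H]2/C=C(\O[Li])c2c(OCc3ccc(OCc4ccccc4)cc3)cc(OCc3ccccc3)cc2OCc2ccc(OCc3ccccc3)cc2)cc1 | intermediate (not isolated)
16 | (2S,3R)-5,7-bis(benzyloxy)-3-(1-{4-(benzyloxy)-2,6-bis[(4-benzyloxybenzyl)oxy]phenyl}-4,4,4-trifluoro-1,3-dioxobutan-2-yl)-2-(4-methoxyphenyl)chroman-4-one (side-chain epimers and enol forms) | COc1ccc([C@H]2Oc3cc(OCc4ccccc4)cc(OCc4ccccc4)c3C(=O)[C@@H]2C(C(=O)C(F)(F)F)C(=O)c2c(OCc3ccc(OCc4ccccc4)cc3)cc(OCc3ccccc3)cc2OCc2ccc(OCc3ccccc3)cc2)cc1 | intermediate (not isolated)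
17 | (2S,3R)-5,7-bis(benzyloxy)-3-(2-{4-(benzyloxy)-2,6-bis[(4-benzyloxybenzyl)oxy]phenyl}-1-diazo-2-oxoethyl)-2-(4-methoxyphenyl)chroman-4-one | COc1ccc([C@H]2Oc3cc(OCc4ccccc4)cc(OCc4ccccc4)c3C(=O)[C@@H]2C(=[N+]=[N-])C(=O)c2c(OCc3ccc(OCc4ccccc4)cc3)cc(OCc3ccccc3)cc2OCc2ccc(OCc3ccccc3)cc2)cc1 | intermediate (key-step precursor)
18 | (2S,3R)-5,7-bis(benzyloxy)-3-{(2S,3S)-7-(benzyloxy)-5-[(4-benzyloxybenzyl)oxy]-2-(4-benzyloxyphenyl)-4-oxochroman-3-yl}-2-(4-methoxyphenyl)chroman-4-one | COc1ccc([C@H]2Oc3cc(OCc4ccccc4)cc(OCc4ccccc4)c3C(=O)[C@@H]2[C@@H]2C(=O)c3c(OCc4ccc(OCc5ccccc5)cc4)cc(OCc4ccccc4)cc3O[C@@H]2c2ccc(OCc4ccccc4)cc2)cc1 | intermediate (key-step product)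
19 | (2S,3R)-5,7-dihydroxy-3-[(2S,3S)-5,7-dihydroxy-2-(4-hydroxyphenyl)-4-oxochroman-3-yl]-2-(4-methoxyphenyl)chroman-4-one | COc1ccc([C@H]2Oc3cc(O)cc(O)c3C(=O)[C@@H]2[C@@H]2C(=O)c3c(O)cc(O)cc3O[C@@H]2c2ccc(O)cc2)cc1 | target

**Step count and risks**

Total step count: 10. Longest linear sequence: 7 steps (steps 1, 2, 3, 7, 8, 9, 10). Steps 4, 5 and 6 form the second branch, equally three steps long, which joins at step 7.

Steps most likely to fail:

1. Step 9 (proposed new method). What may go wrong: the 1,2-hydride shift from C3 to the carbenoid carbon may outrun insertion; the ether oxygen may attack the carbenoid and trigger a [1,2]-benzyl shift; or a mismatched catalyst–substrate pairing may give poor face selectivity, hence a 2'',3''-trans or wrong cis arrangement. Fallback with known chemistry, closing O1''–C2'' instead of C2''–C3'': it sets out from diketone 14. MgBr2·OEt2 (CH2Cl2/Et2O, rt) removes one ortho 4-benzyloxybenzyl group by chelation to the aryl ketone, this electron-rich ether being more labile than the C5 benzyl ether of unit 1, and should give the ortho-hydroxy ketone F1. Enolisation with chlorodicyclohexylborane/Et3N (E enol borinate, excess reagent to cover the phenol) and addition of 4-benzyloxybenzaldehyde at −78 °C should give the anti β-hydroxy ketone F2, to be separated from the anti isomer of opposite facial sense relative to C3. Mitsunobu cyclisation (PPh3, DIAD, THF, 0 °C) then displaces the benzylic hydroxyl by the phenol with inversion, which turns the anti aldol into the 2'',3''-cis flavanone and rejoins the route at 18.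

2. Step 7. What may go wrong: the lithium enolate may open by β-elimination of the ring A phenoxide, with loss of the C2 configuration, or proton transfer from the acidic bromo ketone may quench it before C-alkylation. Fallback with radical instead of ionic C–C bond formation: it sets out from flavanone 6. Soft enolisation (Me3SiOTf, Et3N, CH2Cl2, 0 °C) should give the trimethylsilyl enol ether F3 without a free enolate. Irradiation with blue light in MeCN with fac-Ir(ppy)3, tris(2-phenylpyridinato)iridium (1 mol %), and bromo ketone 12 generates the α-keto radical, which should add to C3 opposite to the C2 aryl group; oxidation of the resulting α-silyloxy radical and loss of the silyl group return the route to diketone 14.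

3. Step 8. What may go wrong: deprotonation at the methine C3 in place of the side-chain CH2 (acylation at the wrong carbon or ring opening of unit 1), or slow C-acylation of the hindered enolate. Fallback without strong base, in which the condensation itself selects the site: it sets out from 14. Heating with tert-butoxybis(dimethylamino)methane (toluene, 80 °C) should convert the CH2 group, the only α-carbon that can lose two hydrogens, into the enaminone F4. Mesyl azide (MeCN, rt) then adds to the enamine double bond and the triazoline fragments to the diazo ketone and an N-sulfonyl formamidine (enaminone variant of the Regitz deformylative diazo transfer), rejoining the route at 17.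

**Further compounds**

F1 | step 9 | (2S,3R)-5,7-bis(benzyloxy)-3-(2-{4-(benzyloxy)-2-[(4-benzyloxybenzyl)oxy]-6-hydroxyphenyl}-2-oxoethyl)-2-(4-methoxyphenyl)chroman-4-one | COc1ccc([C@H]2Oc3cc(OCc4ccccc4)cc(OCc4ccccc4)c3C(=O)[C@@H]2CC(=O)c2c(O)cc(OCc3ccccc3)cc2OCc2ccc(OCc3ccccc3)cc2)cc1
F2 | step 9 | anti aldol adduct (2S,3R)-5,7-bis(benzyloxy)-3-[(2S,3R)-1-{4-(benzyloxy)-2-[(4-benzyloxybenzyl)oxy]-6-hydroxyphenyl}-3-(4-benzyloxyphenyl)-3-hydroxy-1-oxopropan-2-yl]-2-(4-methoxyphenyl)chroman-4-one | COc1ccc([C@H]2Oc3cc(OCc4ccccc4)cc(OCc4ccccc4)c3C(=O)[C@@H]2[C@H](C(=O)c2c(O)cc(OCc3ccccc3)cc2OCc2ccc(OCc3ccccc3)cc2)[C@@H](O)c2ccc(OCc3ccccc3)cc2)cc1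
F3 | step 7 | (2S)-5,7-bis(benzyloxy)-2-(4-methoxyphenyl)-4-(trimethylsilyloxy)-2H-chromene | COc1ccc([C@H]2Oc3cc(OCc4ccccc4)cc(OCc4ccccc4)c3C(O[Si](C)(C)C)=C2)cc1
F4 | step 8 | (2S,3R)-5,7-bis(benzyloxy)-3-(1-{4-(benzyloxy)-2,6-bis[(4-benzyloxybenzyl)oxy]phenyl}-3-(dimethylamino)-1-oxoprop-2-en-2-yl)-2-(4-methoxyphenyl)chroman-4-one (double-bond geometry not fixed) | COc1ccc([C@H]2Oc3cc(OCc4ccccc4)cc(OCc4ccccc4)c3C(=O)[C@@H]2C(=CN(C)C)C(=O)c2c(OCc3ccc(OCc4ccccc4)cc3)cc(OCc3ccccc3)cc2OCc2ccc(OCc3ccccc3)cc2)cc1
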